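Slowness is your first worry: has Tuesday's flask at 80 °C finished in 10 h, and do the hotter flasks end anywhere else?

    substrate + reagent → first product + by-product (k1 = 8.69 L mol⁻¹ h⁻¹, Ea1 = 71.0 kJ mol⁻¹)
    reagent + first product → bis adduct + by-product (k2 = 9.21 L mol⁻¹ h⁻¹, Ea2 = 66.0 kJ mol⁻¹)
    reagent + bis adduct → triple product + by-product (k3 = 24.2 L mol⁻¹ h⁻¹, Ea3 = 67.0 kJ mol⁻¹)
    (constants at 80 °C)

| setting | Tuesday's | Wednesday's | Saturday's | Monday's |
|---|---|---|---|---|
| substrate | 0.16 M | 0.16 M | 0.16 M | 0.16 M |
| reagent | 2.50 equiv | 2.50 equiv | 2.50 equiv | 2.50 equiv |
| temperature | 80 °C |  | 95 °C | 110 °C |
| time | 10 h | 10 h | 10 h | 10 h |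
| remark |  | at 110 °C until 8.0 h, from then on at 80 °C |  |  |

- the constants hold at 80 °C; other temperatures follow from the activation energies

- the flask with the highest share of first product in all that became first product or bis adduct or triple product ("all alike" if they lie within 1.5 percentage points) (Tuesday's / Wednesday's / Saturday's / Monday's / all alike)
- share of first product in all that became first product or bis adduct or triple product, Tuesday's
- share of first product in all that became first product or bis adduct or triple product, Wednesday's
- share of first product in all that became first product or bis adduct or triple product, Saturday's
- share of first product in all that became first product or bis adduct or triple product, Monday's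

**Two times.** At 80 °C the first step has the smallest constant, 8.69 L mol⁻¹ h⁻¹. One over that constant times the charged c(substrate) is 0.719 h; call it the working time. Tuesday's run is far longer than that, 13.9 working times. Monday's working time is shorter still, at 0.109 h.

**The stop.** Full addition takes 3 equiv, but you charge 2.50 equiv, which covers 83.3% of it. Reagent is the limiting reagent. So I expect each flask to stop on reagent, not on the clock.

**Small shifts.** From the coldest flask to the hottest, the later steps speed up less than the first: 5.8 and 6.0 against 6.6. Their activation energies lie below the first step's by 5.00 kJ mol⁻¹ and 4.00 kJ mol⁻¹. I therefore expect first product's share to rise slightly with temperature. My reckoning ends here, with no share in figures.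

**The forecast.** It goes further and gives 14.7%, 15.7%, 15.2% and 15.7% for Tuesday's, Wednesday's, Saturday's and Monday's. Its verdict is all alike: “The spread is under 1.5 points, so all alike”.

**The result.** The simulation gives 14.7%, 15.7%, 15.2% and 15.7%, in the same order, so the verdict is all alike. After its 13.9 working times, Tuesday's flask holds 0.0959% of its reagent at 10.0 h.

**The neighbour.** Take Tuesday's flask with 1.00 equiv of reagent. The charged c(substrate) is unchanged, so the working time is still 0.719 h, and the run is still 13.9 of them. The charge now covers 33.3% of full addition, less than Tuesday's. The reckoning again expects a stop on reagent. At 10.0 h this neighbour holds 0% of its reagent, 39.2% substrate and 35.7% first product, and its share is 58.7%.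

All constants are invented; the rest is arithmetic.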